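# Proposed synthesis of CNP0231327.1 through a nitrosocarbonyl hetero-Diels–Alder reaction

## Analysis of the target

CNP0231327.1 is (2R,3S,6S)-6-[(4S,15S)-4,15-dihydroxyhexadecyl]-2-methylpiperidin-3-ol. It is a piperidine (ring A: N1, C2 to C6) with a methyl group on C2, a hydroxyl on C3 and a sixteen-carbon chain (C1′ to C16′) on C6 that carries secondary hydroxyls at C4′ and C15′. Ring A holds three stereocentres: the methyl group and the chain are cis, the hydroxyl is trans to both, so one chair places all three substituents equatorial. The two chain centres are isolated, with three methylene groups between C6 and C4′ and ten between C4′ and C15′, so neither can be relayed from the ring and each needs its own source of chirality. The target itself is robust (a secondary amine and three alcohols), but late intermediates with a carbonyl or imine at C2 next to the C3 hydroxyl can enolise toward C3. The hard part is the ring: C3 and C6 carry the two heteroatoms in a 1,4 relation with nothing between them to pass stereochemical information, and C2 must then be set against both. The strategy rests on this feature: nitrogen on C6 and oxygen on C3, 1,4-related across C3–C4–C5–C6, have the relative configuration of a cis-3,6-disubstituted 3,6-dihydro-1,2-oxazine, which is what an N=O unit leaves when it adds to one face of an (E,E)-diene C3=C4–C5=C6. C2 is then the carbon of a masked methyl ketone on which the C6 nitrogen closes.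

## Retrosynthetic reasoning

**N1–C2 (25 back to 22).** The N1–C2 bond of target 25 is cut first. C2 is the only ring centre that can be derived from the other two: the cyclic imine 24 has the C6 chain and the C3 hydroxyl pseudo-equatorial, and axial hydride addition places the methyl group equatorial. Imine 24 forms by itself from amino ketone 23, and 23 is the hydrolysis product of amino alcohol 22, in which the ketone is a dioxolane and the chain hydroxyls are silyl ethers. One acid treatment removes all three masks, so no separate deprotection step remains after ring closure.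

**N–O and N-acyl (22 back to 20).** The amine on C6 and the hydroxyl on C3 of 22 are rejoined through an N–O bond, and C4–C5 is taken back to an alkene, giving dihydrooxazine 21. The forward hydrogenation saturates the alkene and breaks the weak N–O bond without touching either stereocentre. Compound 21 comes from the acylated cycloadduct 20. The acyl group is removed while nitrogen still carries oxygen, because an N-alkoxy amide is cleaved cleanly by hydride in the manner of a Weinreb amide. After N–O cleavage the same group would be an ordinary secondary amide. Alkoxide is not relied on here: it attacks N-alkoxy amides slowly and could open the ring by elimination across C3–H and N–O.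

**C6–N and C3–O (20 back to 16 and 18).** This is the disconnection that carries the strategy. Both bonds are cut to give diene 16 and the nitrosocarbonyl compound 19, which is made in the flask from hydroxamic acid 18. Cutting here creates both heteroatom-bearing ring centres in one step with a fixed cis relation. The diene contains no ring stereocentre, so all effort before this point goes into a linear chain. The forward reaction must put nitrogen on C6 and not on C3, and must select one face of the diene.

**C4–C5 (16 back to 14 and 15).** The diene is cut between C4 and C5 into iodoalkene 14 and vinyl ketal 15. Compound 15 is a commercial four-carbon unit that already holds C2, its methyl group and the ketal. Its allylic carbon has no hydrogen, so a Heck coupling can eliminate in one direction only. The (E) geometry of C5=C6 is fixed in 14 and that of C3=C4 by the coupling.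

**C5=C6 and C2′–C3′ (14 back to 7 and 8).** Iodoalkene 14 goes back to terminal alkyne 12 by hydrozirconation and iodination, and 12 to alkynol 11 by silylation. The C2′–C3′ bond of 11 is cut to give epoxide 7 and the Grignard reagent 9 made from bromide 8. The opening occurs at the oxirane CH2, so the C4′ configuration is that of the epoxide. The three methylene groups and the alkyne arrive in one step.

**C4′ oxirane and C13′–C14′ (7 back to 1 and 2).** Epoxide 7 is the resolved epimer of mixture 6, which comes from alkene 5 by epoxidation. The C4′ centre is thus set by hydrolytic kinetic resolution, which gives a single epimer at the price of half the material at an early, cheap stage. Alkene 5 is the silyl ether of alcohol 4. The C13′–C14′ bond of 4 is cut to give Grignard reagent 3 (from bromide 1) and epoxide 2, which supplies C15′ and C16′ from the chiral pool.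

**Auxiliary (18 back to 17).** Hydroxamic acid 18 is made in one step from ester 17.

## Alternatives that were turned down

**Alternative 1:** The ring is cut at both N1–C2 and N1–C6, back to the open-chain hydroxy diketone A2. In the forward step an (R)-selective ω-transaminase (pyridoxal phosphate, sacrificial amine donor) would aminate only the methyl ketone C2. The new amine would condense with the C6 ketone to the cyclic imine A1, and a later reduction would set C6.
- For: C2 is set by the enzyme independently of the ring, no protecting groups are needed, and the ring stage is very short. Reduction of such imines to cis-2,6 products is dependable.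
- Against: C2 lies next to the free C3 carbinol, so A2 is an α-hydroxy ketone that can isomerise through its enediol in buffer during the long reaction times a lipophilic C22 substrate would need. Enzyme acceptance of this substrate cannot be planned without screening. A2 still needs three stereocentres and is a 1,5-diketone open to aldol closure.
- Comparison: alternative 1 is stronger on step economy at the ring and on the C2 configuration once an enzyme is found. The chosen strategy needs no screening, fixes C3 and C6 together, and never exposes a hydroxy diketone.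

**Alternative 2:** The C4=C5 bond of tetrahydropyridine A3 is cut and traced to cycloheptene A4. In the forward step a second-generation Hoveyda–Grubbs catalyst under ethylene would perform a ring-rearrangement metathesis: the N-tethered vinyl group closes ring A while the seven-membered ring opens into C1′–C5′ ending in a vinyl group.
- For: C6 and C4′ come from one cis-1,4-disubstituted ring, and all ring A centres exist before ring closure, so no face selectivity is at stake.
- Against: cycloheptene has little strain, so ring opening is weakly driven. The basic secondary amine of A4 binds ruthenium and would need protection or protonation. A4 needs an enantiopure cis-1,4 pattern on the seven-membered ring, a separately made C2–C3 amino alcohol unit and a stereospecific C–N coupling. A3 still lacks C6′ to C16′, which must be added by cross-metathesis and hydrogenation.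
- Comparison: alternative 2 is stronger in the stereochemical security of the ring. The chosen route is clearly shorter and builds the chain centres from epoxides.

**Alternative 3:** The N1–C2 bond is cut back to amino alkyne A6. In the forward step NaAuCl4 (trivalent gold) would activate the terminal alkyne, the C6 amine would add 6-exo-dig in the Markovnikov sense, and the 2-methyl cyclic imine would be reduced in the same flask to piperidine A5.
- For: the closure is regiochemically unambiguous and mild. The C3 oxygen stays silylated, so no α-hydroxy imine is exposed. Each stereocentre of A6 can be set by a separate reagent-controlled reaction.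
- Against: C3 and C6 then need two separate asymmetric steps, amine protection and deprotection, and a longer linear sequence. Free primary amines also bind gold.
- Comparison: alternative 3 is as strong or stronger in the predictability of each centre and in the safety of the final closure. The chosen route makes both heteroatom-bearing centres in one step with fixed relative configuration and is several steps shorter, at the price of a face selectivity that still has to be shown.

Key step: step 10

## Route

Remark on numbering: atom labels N1, C2 to C6 and C1′ to C16′ are those of the target and are used for all intermediates.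

Remark on the auxiliary: nitroso compound 19 has to attack the diene face that leads to 20. The enantiomer of ester 17 used for this is assigned by a test reaction.

Step 1
Reactants: 1 11-bromoundec-1-ene; 2 (S)-2-methyloxirane ((S)-propylene oxide)
Product: 4 (2S)-tetradec-13-en-2-ol, via undec-10-enylmagnesium bromide 3 (not isolated)
Conditions: Mg, THF, 40 °C; then CuI (10 mol %), 2, THF, −30 → 0 °C
Reagents that add atoms: none
Why: Copper-catalysed Grignard opening of a terminal epoxide at its unsubstituted carbon (SN2). The stereocentre of 2 is not touched and becomes C15′ (S).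

Step 2
Reactants: 4 (2S)-tetradec-13-en-2-ol
Product: 5 tert-butyldimethyl[(2S)-tetradec-13-en-2-yloxy]silane
Conditions: TBSCl, imidazole, DMF, rt
Reagents that add atoms: tert-butyldimethylsilyl chloride (TBSCl), CC(C)(C)[Si](C)(C)Cl
Why: Standard imidazole-mediated silylation of a secondary alcohol. The ether should survive every step up to the final acid treatment.

Step 3
Reactants: 5 tert-butyldimethyl[(2S)-tetradec-13-en-2-yloxy]silane
Product: 6 tert-butyldimethyl{[(2S)-12-(oxiran-2-yl)dodecan-2-yl]oxy}silane (both epimers at the oxirane carbon)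
Conditions: mCPBA, NaHCO3, CH2Cl2, 0 °C → rt
Reagents that add atoms: 3-chloroperoxybenzoic acid (mCPBA), OOC(=O)c1cccc(Cl)c1
Why: Prilezhaev epoxidation of the monosubstituted alkene. The remote stereocentre gives no induction, so both oxirane epimers are expected and are resolved in step 4.

Step 4
Reactants: 6 tert-butyldimethyl{[(2S)-12-(oxiran-2-yl)dodecan-2-yl]oxy}silane (epimer mixture)
Product: 7 tert-butyldimethyl({(2S)-12-[(2S)-oxiran-2-yl]dodecan-2-yl}oxy)silane
Conditions: (S,S)-Co(salen)(OAc) (0.5 mol %; salen = N,N′-bis(3,5-di-tert-butylsalicylidene)cyclohexane-1,2-diamine dianion), H2O (0.55 equiv), THF, 0 °C → rt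
Reagents that add atoms: none
Why: Jacobsen hydrolytic kinetic resolution: the chiral salen complex of trivalent cobalt hydrates the (R)-oxirane epimer much faster and leaves the (S)-epimer, whose oxirane carbon becomes C4′. The catalyst enantiomer is the one that spares (S)-2-alkyloxiranes, and the polar diol is removed by chromatography.

Step 5
Reactants: 7 tert-butyldimethyl({(2S)-12-[(2S)-oxiran-2-yl]dodecan-2-yl}oxy)silane; 8 (4-bromobut-1-yn-1-yl)trimethylsilane
Product: 11 (6S,17S)-17-[(tert-butyldimethylsilyl)oxy]octadec-1-yn-6-ol, via silylbutynylmagnesium bromide 9 (not isolated), via C-silylated alkynol 10 (not isolated)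
Conditions: 8, Mg, THF, rt; then CuI (10 mol %), 7, THF, −30 → 0 °C; crude product then K2CO3, MeOH, rt
Reagents that add atoms: none
Why: Copper-catalysed SN2 opening of the terminal epoxide at CH2 by the homopropargylic Grignard reagent keeps the C4′ configuration and brings in C5, C6 and C1′ to C2′ at once. Methanolysis of the alkynyl C–Si bond then frees the terminal alkyne.

Step 6
Reactants: 11 (6S,17S)-17-[(tert-butyldimethylsilyl)oxy]octadec-1-yn-6-ol
Product: 12 (6S,17S)-6,17-bis[(tert-butyldimethylsilyl)oxy]octadec-1-yne
Conditions: TBSCl, imidazole, DMF, rt → 40 °C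
Reagents that add atoms: tert-butyldimethylsilyl chloride (TBSCl), CC(C)(C)[Si](C)(C)Cl
Why: Silylation of the C4′ hydroxyl; the terminal alkyne C–H is not affected under imidazole conditions.

Step 7
Reactants: 12 (6S,17S)-6,17-bis[(tert-butyldimethylsilyl)oxy]octadec-1-yne
Product: 14 (1E,6S,17S)-6,17-bis[(tert-butyldimethylsilyl)oxy]-1-iodooctadec-1-ene, via alkenylzirconocene chloride 13 (not isolated)
Conditions: Cp2Zr(H)Cl, THF, rt; then I2, THF, 0 °C
Reagents that add atoms: iodine, II
Why: Hydrozirconation is a syn, anti-Markovnikov addition that places zirconium on the terminal carbon. Iodinolysis of the C–Zr bond with retention gives the (E)-iodoalkene, which fixes the C5=C6 geometry.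

Step 8
Reactants: 14 (1E,6S,17S)-6,17-bis[(tert-butyldimethylsilyl)oxy]-1-iodooctadec-1-ene; 15 2-methyl-2-vinyl-1,3-dioxolane
Product: 16 2-[(1E,3E,8S,19S)-8,19-bis[(tert-butyldimethylsilyl)oxy]icosa-1,3-dien-1-yl]-2-methyl-1,3-dioxolane
Conditions: Pd(OAc)2 (5 mol %), Bu4NCl, K2CO3, 15 (3 equiv), DMF, 40 °C
Reagents that add atoms: none
Why: Mizoroki–Heck reaction under Jeffery conditions: zerovalent palladium formed from Pd(OAc)2 inserts into the C–I bond with retention, and the alkenyl group adds to the unsubstituted carbon of 15. β-Hydride elimination can only occur toward the new C4–C5 bond because the ketal carbon bears no hydrogen, so the (E,E)-diene should result.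

Step 9
Reactants: 17 methyl 2-hydroxy-2-phenylacetate (methyl mandelate)
Product: 18 N,2-dihydroxy-2-phenylacetamide (mandelohydroxamic acid)
Conditions: NH2OH (50 % in H2O, excess), MeOH, 0 °C → rt
Reagents that add atoms: hydroxylamine, NO
Why: Aminolysis of the activated α-hydroxy ester by hydroxylamine, an α-effect nucleophile. No strong base is present, so the benzylic stereocentre should stay intact.

Step 10
Reactants: 16 2-[(1E,3E,8S,19S)-8,19-bis[(tert-butyldimethylsilyl)oxy]icosa-1,3-dien-1-yl]-2-methyl-1,3-dioxolane; 18 N,2-dihydroxy-2-phenylacetamide of the handedness required for the (3S,6S)-oxazine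
Product: 20 1-[(3S,6S)-3-[(4S,15S)-4,15-bis[(tert-butyldimethylsilyl)oxy]hexadecyl]-6-(2-methyl-1,3-dioxolan-2-yl)-3,6-dihydro-2H-1,2-oxazin-2-yl]-2-hydroxy-2-phenylethan-1-one, via nitrosocarbonyl compound 19 (not isolated)
Conditions: 18 (1.5 equiv), Et4NIO4 (1.5 equiv, slow addition), CH2Cl2, −78 → −20 °C
Reagents that add atoms: none
Why: Periodate oxidises hydroxamic acid 18 to the transient nitrosocarbonyl compound 19, which is trapped at once by the s-cis conformer of diene 16 in a concerted, asynchronous [4+2] cycloaddition; the closest known reaction type is the acylnitroso hetero-Diels–Alder reaction of α-hydroxyacyl nitroso dienophiles and of sorbaldehyde acetals. The 3,6-dihydro-2H-1,2-oxazine ring is closed intermolecularly by two new σ bonds, C6–N and C3–O, in a (4+2) ring formation with N=O as the two-atom partner. Because the addition is suprafacial on an (E,E)-diene, the hydrogens on C3 and C6 end on the same ring face; this cis relation in the oxazine is the trans relation of hydroxyl and chain in ring A. For regiochemistry, the C–N bond is the more advanced one in the transition state and nitrogen carries the bulky acyl group, so it should go to C6, the terminus with a primary alkyl substituent, while oxygen goes to C3, which is flanked by the quaternary, inductively withdrawing ketal carbon. The absolute configuration at C3 and C6 is controlled by the mandeloyl stereocentre: its internal hydrogen bond holds the acyl nitroso unit in one planar conformation and the phenyl group screens one face, so the diene should approach anti to phenyl with the acyl group endo. The step therefore needs regio- and π-facial selectivity, the cis relation being automatic; the non-coordinating solvent and low temperature are chosen to keep the hydrogen bond intact. The two possible ring diastereomers differ in their relation to three fixed stereocentres and should be separable by chromatography.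

Step 11
Reactants: 20 1-[(3S,6S)-3-[(4S,15S)-4,15-bis[(tert-butyldimethylsilyl)oxy]hexadecyl]-6-(2-methyl-1,3-dioxolan-2-yl)-3,6-dihydro-2H-1,2-oxazin-2-yl]-2-hydroxy-2-phenylethan-1-one
Product: 21 (3S,6S)-3-[(4S,15S)-4,15-bis[(tert-butyldimethylsilyl)oxy]hexadecyl]-6-(2-methyl-1,3-dioxolan-2-yl)-3,6-dihydro-2H-1,2-oxazine
Conditions: iBu2AlH (3.5 equiv), THF, −78 → −40 °C; aq. potassium sodium tartrate (KNaC4H4O6)
Reagents that add atoms: none
Why: The acylated oxazine nitrogen is an N-alkoxy amide of the Weinreb type: after deprotonation of the hydroxyl, hydride adds once to the carbonyl and the chelated aluminium hemiaminal collapses on work-up to the aldehyde and the N–H oxazine (reductive N-deacylation). The N–O bond, alkene, ketal and silyl ethers are inert to the reagent at this temperature.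

Step 12
Reactants: 21 (3S,6S)-3-[(4S,15S)-4,15-bis[(tert-butyldimethylsilyl)oxy]hexadecyl]-6-(2-methyl-1,3-dioxolan-2-yl)-3,6-dihydro-2H-1,2-oxazine
Product: 22 (1S,4S,8S,19S)-4-amino-8,19-bis[(tert-butyldimethylsilyl)oxy]-1-(2-methyl-1,3-dioxolan-2-yl)icosan-1-ol
Conditions: H2 (1 atm), Raney Ni, EtOH, rt
Reagents that add atoms: none
Why: Catalytic hydrogenation saturates C4=C5 and hydrogenolyses the weak N–O bond, unveiling the C6 amine and the C3 hydroxyl with both configurations unchanged. Silyl ethers and the ketal are inert under neutral conditions.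

Step 13
Reactants: 22 (1S,4S,8S,19S)-4-amino-8,19-bis[(tert-butyldimethylsilyl)oxy]-1-(2-methyl-1,3-dioxolan-2-yl)icosan-1-ol
Product: 25 (2R,3S,6S)-6-[(4S,15S)-4,15-dihydroxyhexadecyl]-2-methylpiperidin-3-ol (the target), via amino ketone hydrochloride 23 (not isolated), via cyclic imine 24 (not isolated)
Conditions: 3 M aq. HCl–THF (1:2), 40 °C; then NaHCO3 to pH 8, MeOH, NaBH4, −20 → 0 °C
Reagents that add atoms: none
Why: Acid hydrolysis removes the dioxolane and both silyl ethers; on neutralisation the C6 amine condenses with the C2 ketone to the six-membered cyclic imine, which NaBH4 reduces (intramolecular reductive amination). Hydride should add axially to the half-chair that carries the C6 chain and the C3 hydroxyl pseudo-equatorial, so the methyl group ends equatorial, cis to the chain and trans to the hydroxyl, which is (2R).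

## Compound list

1 | 11-bromoundec-1-ene | C=CCCCCCCCCCBr | starting material
2 | (S)-2-methyloxirane ((S)-propylene oxide) | C[C@H]1CO1 | starting material
3 | undec-10-en-1-ylmagnesium bromide | C=CCCCCCCCCC[Mg]Br | intermediate
4 | (2S)-tetradec-13-en-2-ol | C[C@H](O)CCCCCCCCCCC=C | intermediate
5 | tert-butyldimethyl[(2S)-tetradec-13-en-2-yloxy]silane | C[C@H](O[Si](C)(C)C(C)(C)C)CCCCCCCCCCC=C | intermediate
6 | tert-butyldimethyl{[(2S)-12-(oxiran-2-yl)dodecan-2-yl]oxy}silane (both oxirane epimers) | C[C@H](O[Si](C)(C)C(C)(C)C)CCCCCCCCCCC1CO1 | intermediate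
7 | tert-butyldimethyl({(2S)-12-[(2S)-oxiran-2-yl]dodecan-2-yl}oxy)silane | C[C@H](O[Si](C)(C)C(C)(C)C)CCCCCCCCCC[C@H]1CO1 | intermediate
8 | (4-bromobut-1-yn-1-yl)trimethylsilane | C[Si](C)(C)C#CCCBr | starting material
9 | [4-(trimethylsilyl)but-3-yn-1-yl]magnesium bromide | C[Si](C)(C)C#CCC[Mg]Br | intermediate
10 | (6S,17S)-17-[(tert-butyldimethylsilyl)oxy]-1-(trimethylsilyl)octadec-1-yn-6-ol | C[Si](C)(C)C#CCCC[C@@H](O)CCCCCCCCCC[C@H](C)O[Si](C)(C)C(C)(C)C | intermediate
11 | (6S,17S)-17-[(tert-butyldimethylsilyl)oxy]octadec-1-yn-6-ol | C#CCCC[C@@H](O)CCCCCCCCCC[C@H](C)O[Si](C)(C)C(C)(C)C | intermediate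
12 | (6S,17S)-6,17-bis[(tert-butyldimethylsilyl)oxy]octadec-1-yne | C#CCCC[C@@H](O[Si](C)(C)C(C)(C)C)CCCCCCCCCC[C@H](C)O[Si](C)(C)C(C)(C)C | intermediate
13 | chlorobis(cyclopentadienyl)[(1E,6S,17S)-6,17-bis[(tert-butyldimethylsilyl)oxy]octadec-1-en-1-yl]zirconium | Cl[Zr](/C=C/CCC[C@@H](O[Si](C)(C)C(C)(C)C)CCCCCCCCCC[C@H](C)O[Si](C)(C)C(C)(C)C)(C1C=CC=C1)C1C=CC=C1 | intermediate
14 | (1E,6S,17S)-6,17-bis[(tert-butyldimethylsilyl)oxy]-1-iodooctadec-1-ene | I/C=C/CCC[C@@H](O[Si](C)(C)C(C)(C)C)CCCCCCCCCC[C@H](C)O[Si](C)(C)C(C)(C)C | intermediate
15 | 2-methyl-2-vinyl-1,3-dioxolane | CC1(C=C)OCCO1 | starting material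
16 | 2-[(1E,3E,8S,19S)-8,19-bis[(tert-butyldimethylsilyl)oxy]icosa-1,3-dien-1-yl]-2-methyl-1,3-dioxolane | CC1(OCCO1)/C=C/C=C/CCC[C@@H](O[Si](C)(C)C(C)(C)C)CCCCCCCCCC[C@H](C)O[Si](C)(C)C(C)(C)C | intermediate
17 | methyl 2-hydroxy-2-phenylacetate (methyl mandelate, one enantiomer; structures 17 to 20 do not show the hand of the mandeloyl group) | COC(=O)C(O)c1ccccc1 | starting material
18 | N,2-dihydroxy-2-phenylacetamide (mandelohydroxamic acid) | ONC(=O)C(O)c1ccccc1 | intermediate
19 | 2-hydroxy-1-nitroso-2-phenylethan-1-one | O=NC(=O)C(O)c1ccccc1 | intermediate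
20 | 1-[(3S,6S)-3-[(4S,15S)-4,15-bis[(tert-butyldimethylsilyl)oxy]hexadecyl]-6-(2-methyl-1,3-dioxolan-2-yl)-3,6-dihydro-2H-1,2-oxazin-2-yl]-2-hydroxy-2-phenylethan-1-one | O1N(C(=O)C(O)c2ccccc2)[C@@H](CCC[C@@H](O[Si](C)(C)C(C)(C)C)CCCCCCCCCC[C@H](C)O[Si](C)(C)C(C)(C)C)C=C[C@H]1C3(C)OCCO3 | intermediate
21 | (3S,6S)-3-[(4S,15S)-4,15-bis[(tert-butyldimethylsilyl)oxy]hexadecyl]-6-(2-methyl-1,3-dioxolan-2-yl)-3,6-dihydro-2H-1,2-oxazine | O1N[C@@H](CCC[C@@H](O[Si](C)(C)C(C)(C)C)CCCCCCCCCC[C@H](C)O[Si](C)(C)C(C)(C)C)C=C[C@H]1C2(C)OCCO2 | intermediate
22 | (1S,4S,8S,19S)-4-amino-8,19-bis[(tert-butyldimethylsilyl)oxy]-1-(2-methyl-1,3-dioxolan-2-yl)icosan-1-ol | CC1(OCCO1)[C@@H](O)CC[C@@H](N)CCC[C@@H](O[Si](C)(C)C(C)(C)C)CCCCCCCCCC[C@H](C)O[Si](C)(C)C(C)(C)C | intermediate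
23 | (3S,6S,10S,21S)-6-amino-3,10,21-trihydroxydocosan-2-one hydrochloride | CC(=O)[C@@H](O)CC[C@@H](N)CCC[C@@H](O)CCCCCCCCCC[C@H](C)O.Cl | intermediate
24 | (3S,6S)-6-[(4S,15S)-4,15-dihydroxyhexadecyl]-2-methyl-3,4,5,6-tetrahydropyridin-3-ol | CC1=N[C@@H](CCC[C@@H](O)CCCCCCCCCC[C@H](C)O)CC[C@@H]1O | intermediate
25 | (2R,3S,6S)-6-[(4S,15S)-4,15-dihydroxyhexadecyl]-2-methylpiperidin-3-ol | C[C@H](O)CCCCCCCCCC[C@H](O)CCC[C@H]1CC[C@H](O)[C@@H](C)N1 | target

## Step count and least certain steps

Total: 13 steps. Longest linear sequence: 12 steps (steps 1 to 8 and 10 to 13, from bromide 1); step 9 is a one-step side branch.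

**Step 10 (key step).**
- Risk: insufficient π-facial discrimination is the most likely failure. The mandeloyl stereocentre sits three atoms from the forming bonds, and a flexible acyclic diene offers less contact than the cyclic dienes on which this auxiliary is proven. The sense of induction is also unproven here. Lesser risks are erosion of regiocontrol and decomposition of the transient nitroso species before capture.
- Fallback: a chloronitroso hetero-Diels–Alder reaction, setting out from diene 16 and returning at oxazine 21. 2,3:5,6-Di-O-isopropylidene-L-mannofuranose (from L-mannose) is condensed with hydroxylamine to 2,3:5,6-di-O-isopropylidene-L-mannose oxime F1. Chlorination with tert-butyl hypochlorite gives 2,3:5,6-di-O-isopropylidene-1-C-nitroso-α-L-mannofuranosyl chloride F2. This adds to 16 in CHCl3–iPrOH at low temperature, and the primary N-(1-chloromannofuranosyl) cycloadduct F3 is solvolysed in the flask to the hydrochloride of 21, which NaHCO3 sets free. Step 11 is then not needed. The stereocentres of this reagent lie directly on the nitroso carbon, but its face preference on this diene would have to be established just as for 18.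

**Step 11.**
- Risk: incomplete reduction, because the aluminium alkoxide formed at the mandeloyl hydroxyl can hold the carbonyl in an unreactive chelate. Forcing the reaction risks cleavage of the N–O bond.
- Fallback: oxidative activation, from 20 back to 21. Dess–Martin oxidation of the mandeloyl hydroxyl gives 1-[(3S,6S)-3-[(4S,15S)-4,15-bis[(tert-butyldimethylsilyl)oxy]hexadecyl]-6-(2-methyl-1,3-dioxolan-2-yl)-3,6-dihydro-2H-1,2-oxazin-2-yl]-2-phenylethane-1,2-dione F4. Its 1,2-dicarbonyl unit is cleaved by H2O2–NaHCO3 in THF–H2O at 0 °C to benzoic acid and an N-carboxylate, which loses carbon dioxide to give 21.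

**Step 13.**
- Risk: slow hydrolysis of the dioxolane, which lies next to the C3 hydroxyl and near a protonated amine. Enolisation of the α-hydroxy ketone or imine toward C3 could occur before reduction, and facial control at C2 could be incomplete.
- Fallback: N-protection and hydrogenative ring closure, from 22 to 25. Acylation with benzyl chloroformate and NaHCO3 gives benzyl N-[(1S,4S,8S,19S)-8,19-bis[(tert-butyldimethylsilyl)oxy]-1-hydroxy-1-(2-methyl-1,3-dioxolan-2-yl)icosan-4-yl]carbamate F5. With no ammonium ion nearby, aqueous HCl in THF should hydrolyse ketal and silyl ethers under milder conditions to benzyl N-[(3S,6S,10S,21S)-3,10,21-trihydroxy-2-oxodocosan-6-yl]carbamate F6. Hydrogenation over Pd/C in MeOH then removes the carbamate, and the imine is reduced as it forms, so it never accumulates.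

**Step 8.**
- Risk: insertion with the opposite regiochemistry (branched diene), E/Z isomerisation of the diene through reversible hydropalladation, and homocoupling of 14.
- Fallback: Suzuki–Miyaura coupling, from 14 back to 16. Ketalisation of but-3-yn-2-one with 1,2-bis(trimethylsilyloxy)ethane and TMSOTf gives 2-ethynyl-2-methyl-1,3-dioxolane F7. Hydroboration with pinacolborane, catalysed by Cp2Zr(H)Cl, gives 2-methyl-2-[(E)-2-(4,4,5,5-tetramethyl-1,3,2-dioxaborolan-2-yl)ethenyl]-1,3-dioxolane F8. Coupling of F8 with 14 (Pd(PPh3)4, a complex of zerovalent palladium; K3PO4; THF–H2O; 50 °C) joins C4 to C5 with both alkene geometries already fixed in the partners.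

## Further compounds

F1 | step 10 | 2,3:5,6-di-O-isopropylidene-L-mannose oxime | ON=C[C@@H]1OC(C)(C)O[C@@H]1[C@@H](O)[C@@H]1COC(C)(C)O1
F2 | step 10 | 2,3:5,6-di-O-isopropylidene-1-C-nitroso-α-L-mannofuranosyl chloride | O=N[C@@]1(Cl)O[C@@H]([C@@H]2COC(C)(C)O2)[C@H]2OC(C)(C)O[C@@H]12
F3 | step 10 | N-(1-chloro-2,3:5,6-di-O-isopropylidene-L-mannofuranosyl) derivative of 21 (primary cycloadduct) | O1N([C@@]2(Cl)O[C@@H]([C@@H]3COC(C)(C)O3)[C@H]3OC(C)(C)O[C@@H]23)[C@@H](CCC[C@@H](O[Si](C)(C)C(C)(C)C)CCCCCCCCCC[C@H](C)O[Si](C)(C)C(C)(C)C)C=C[C@H]1C4(C)OCCO4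
F4 | step 11 | 1-[(3S,6S)-3-[(4S,15S)-4,15-bis[(tert-butyldimethylsilyl)oxy]hexadecyl]-6-(2-methyl-1,3-dioxolan-2-yl)-3,6-dihydro-2H-1,2-oxazin-2-yl]-2-phenylethane-1,2-dione | O1N(C(=O)C(=O)c2ccccc2)[C@@H](CCC[C@@H](O[Si](C)(C)C(C)(C)C)CCCCCCCCCC[C@H](C)O[Si](C)(C)C(C)(C)C)C=C[C@H]1C3(C)OCCO3
F5 | step 13 | benzyl N-[(1S,4S,8S,19S)-8,19-bis[(tert-butyldimethylsilyl)oxy]-1-hydroxy-1-(2-methyl-1,3-dioxolan-2-yl)icosan-4-yl]carbamate | CC1(OCCO1)[C@@H](O)CC[C@@H](NC(=O)OCc1ccccc1)CCC[C@@H](O[Si](C)(C)C(C)(C)C)CCCCCCCCCC[C@H](C)O[Si](C)(C)C(C)(C)C
F6 | step 13 | benzyl N-[(3S,6S,10S,21S)-3,10,21-trihydroxy-2-oxodocosan-6-yl]carbamate | CC(=O)[C@@H](O)CC[C@@H](NC(=O)OCc1ccccc1)CCC[C@@H](O)CCCCCCCCCC[C@H](C)O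
F7 | step 8 | 2-ethynyl-2-methyl-1,3-dioxolane | CC1(C#C)OCCO1
F8 | step 8 | 2-methyl-2-[(E)-2-(4,4,5,5-tetramethyl-1,3,2-dioxaborolan-2-yl)ethenyl]-1,3-dioxolane | CC1(OCCO1)/C=C/B1OC(C)(C)C(C)(C)O1
A1 | alternative 1 | (2R,3S)-6-[(4S,15S)-4,15-dihydroxyhexadecyl]-2-methyl-2,3,4,5-tetrahydropyridin-3-ol | C[C@H]1N=C(CCC[C@@H](O)CCCCCCCCCC[C@H](C)O)CC[C@@H]1O
A2 | alternative 1 | (3S,10S,21S)-3,10,21-trihydroxydocosane-2,6-dione | CC(=O)[C@@H](O)CCC(=O)CCC[C@@H](O)CCCCCCCCCC[C@H](C)O
A3 | alternative 2 | (2R,3S,6S)-3-[(tert-butyldimethylsilyl)oxy]-6-[(4R)-4-[(tert-butyldimethylsilyl)oxy]hex-5-en-1-yl]-2-methyl-1,2,3,6-tetrahydropyridine | C[C@H]1N[C@@H](CCC[C@@H](O[Si](C)(C)C(C)(C)C)C=C)C=C[C@@H]1O[Si](C)(C)C(C)(C)C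
A4 | alternative 2 | (1S,4R)-4-[(tert-butyldimethylsilyl)oxy]-N-[(2R,3S)-3-[(tert-butyldimethylsilyl)oxy]pent-4-en-2-yl]cyclohept-2-en-1-amine | C=C[C@H](O[Si](C)(C)C(C)(C)C)[C@@H](C)N[C@@H]1C=C[C@H](O[Si](C)(C)C(C)(C)C)CCC1
A5 | alternative 3 | (2R,3S,6S)-6-[(4S,15S)-4,15-bis[(tert-butyldimethylsilyl)oxy]hexadecyl]-3-[(tert-butyldimethylsilyl)oxy]-2-methylpiperidine | C[C@H]1N[C@@H](CCC[C@@H](O[Si](C)(C)C(C)(C)C)CCCCCCCCCC[C@H](C)O[Si](C)(C)C(C)(C)C)CC[C@@H]1O[Si](C)(C)C(C)(C)C
A6 | alternative 3 | (3S,6S,10S,21S)-3,10,21-tris[(tert-butyldimethylsilyl)oxy]docos-1-yn-6-amine | C#C[C@@H](O[Si](C)(C)C(C)(C)C)CC[C@@H](N)CCC[C@@H](O[Si](C)(C)C(C)(C)C)CCCCCCCCCC[C@H](C)O[Si](C)(C)C(C)(C)C
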